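The cyclohexanone is cut across C1–C2 and C3–C4 (ring numbered from the carbonyl C1 through C2(OAng), C3 (side chain), C4(OAng), C5(OH) to C6(Me,OH)). The oxygens on C1, C2 and C4 are the handles: C1 and C4 are C2 and C5 of a 2-silyloxy-3-methylfuran whose ring oxygen is the C4 oxygen, and a temporary diisopropylsilylene joins the C1 and C2 oxygens, linking the furan to the silyl dienol ether of the side-chain enal. One intramolecular furan Diels–Alder reaction forms both bonds and sets C2, C3 and C4; cleaving the silicon unveils the C1 ketone, the C5=C6 enone and both carbinols. The tether reverses the intrinsic regiochemistry.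

Key step: step 6

Remark on the chemistry: Ang = angeloyl = (Z)-2-methylbut-2-enoyl. All ring compounds use the ring numbering above. "Side chain" in 9–16 means (3S)-3-(angeloyloxy)-6-methylhepta-1,5-dien-2-yl.

Assumption: 1, 6, angelic acid, diisopropylsilyl bis(triflate) and the D-fructose-derived Shi ketone are taken as commercially available.

Step 1
Reactants: 1 (2E)-4,4-dimethoxy-2-methylbut-2-enal
Product: 2 (2E,4S)-1,1-dimethoxy-3-methylhepta-2,6-dien-4-ol
Conditions: (−)-Ipc2BOMe, allylMgBr, Et2O, 0 °C to rt; then 1, −78 °C; NaOH, H2O2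
Reagents that add atoms: allylmagnesium bromide, C=CC[Mg]Br
Why: Brown allylboration through a chair Zimmerman–Traxler transition state, in which the (+)-α-pinene-derived isopinocampheyl groups should send the allyl group to the Si face of the enal and set the carbinol (the later side-chain stereocentre) as S.

Step 2
Reactants: 2 (2E,4S)-1,1-dimethoxy-3-methylhepta-2,6-dien-4-ol
Product: 3 (2E,4S)-1,1-dimethoxy-3,7-dimethylocta-2,6-dien-4-ol
Conditions: second-generation Grubbs catalyst (3 mol%), 2-methyl-2-butene (solvent), 40 °C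
Reagents that add atoms: 2-methyl-2-butene, CC=C(C)C
Why: Olefin cross-metathesis of the terminal alkene with excess 2-methyl-2-butene should cap it as the prenyl group, while the trisubstituted acetal alkene stays inert.

Step 3
Reactants: 3 (2E,4S)-1,1-dimethoxy-3,7-dimethylocta-2,6-dien-4-ol
Product: 4 (2E,4S)-1,1-dimethoxy-3,7-dimethylocta-2,6-dien-4-yl angelate
Conditions: angelic acid, 2,4,6-trichlorobenzoyl chloride, Et3N, toluene, rt; then 3, 80 °C
Reagents that add atoms: angelic acid, C/C=C(/C)C(=O)O
Why: Yamaguchi esterification through the mixed anhydride without DMAP should acylate the secondary alcohol without Z to E isomerisation of the angelate and without touching the acetal.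

Step 4
Reactants: 4 (2E,4S)-1,1-dimethoxy-3,7-dimethylocta-2,6-dien-4-yl angelate
Product: 5 (2E,4S)-3,7-dimethyl-1-oxoocta-2,6-dien-4-yl angelate
Conditions: Amberlyst-15, acetone/H2O, rt
Reagents that add atoms: water, O
Why: Mild acid hydrolysis of the α,β-unsaturated dimethyl acetal should give the (E)-enal, whose C3 methyl is cis to the formyl group, and leave the allylic angelate intact.

Step 5
Reactants: 5 (2E,4S)-3,7-dimethyl-1-oxoocta-2,6-dien-4-yl angelate, 6 3-methylfuran-2(5H)-one
Product: 8 (1E,4S)-1-{[diisopropyl(3-methylfuran-2-yloxy)silyl]oxy}-7-methyl-3-methylideneocta-1,6-dien-4-yl angelate, via dienyloxysilyl triflate 7 (not isolated)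
Conditions: iPr2Si(OTf)2 (1.05 equiv), Et3N, CH2Cl2, −78 °C, 5 added slowly; then 6, Et3N, −78 to 0 °C; filtration through basic alumina
Reagents that add atoms: diisopropylsilyl bis(trifluoromethanesulfonate), CC(C)[Si](OS(=O)(=O)C(F)(F)F)(OS(=O)(=O)C(F)(F)F)C(C)C
Why: Sequential soft enolisation, in which the bis(triflate) O-silylates the enal and Et3N removes a proton of the C3 methyl to give the (1E)-dienyl silyl triflate, whose less reactive second Si–OTf bond then turns the butenolide into the 2-silyloxyfuran, should give the unsymmetrical silyl bis-enol ether.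

Step 6
Reactants: 8 (1E,4S)-1-{[diisopropyl(3-methylfuran-2-yloxy)silyl]oxy}-7-methyl-3-methylideneocta-1,6-dien-4-yl angelate
Product: 10 2,4-dihydroxy-6-methyl-3-(side chain)cyclohex-5-en-1-one (2-OH and 4-OH cis; side chain trans to both), via oxanorbornene silyl ketal 9 (not isolated)
Conditions: toluene (0.01 M), 2,6-di-tert-butyl-4-methylpyridine (cat.), BHT, 110 °C, sealed tube; then HF·pyridine, THF, 0 °C
Reagents that add atoms: none
Why: Proposed new method: a thermal intramolecular Diels–Alder reaction of the 2-silyloxyfuran (4π; furan C2 and C5 are the later C1 and C4) with the enol-ether double bond of the silyloxydiene (2π; the later C2=C3) should give the bridged silyl ketal, and HF then cleaves both Si–O bonds so that the bridged hemiketal collapses to the C1 ketone and frees the C4 hydroxyl; the closest known reactions are intramolecular furan Diels–Alder reactions of 2-amidofurans with unactivated tethered alkenes (driven by opening of the oxygen bridge), silicon-tethered intramolecular Diels–Alder reactions and intermolecular cycloadditions of 2-silyloxyfurans. The carbocycle is closed by the concerted [4+2] addition and the 1,3-dioxa-2-silolane is closed as the five-membered ring of a fused-mode closure across the three-atom O–Si–O link, with the tether exo. The tether enforces the C1–C2/C3–C4 regiochemistry, opposite to the polar preference of a free silyloxyfuran (nucleophilic at its C5), and holds the C2 oxygen syn to the oxygen bridge, so the C2 and C4 oxygens end up cis. The E geometry of the enol ether puts the C3 side chain trans to the C2 oxygen, hence endo and also trans to the C4 oxygen. The absolute sense rests only on 1,4-induction from the side-chain carbinol through allylic strain, so a modest bias at best is expected, and the two diastereomers, each a single enantiomer, are to be separated at the stage of 10. The step needs the furan to react as the 4π partner and the bis-enol silane to survive until it cyclises, which the aromatic electron-rich silyloxyfuran, the C3 methyl (it hinders the alternative mode across furan C2=C3) and base-buffered aprotic conditions should secure.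

Step 7
Reactants: 10 2,4-dihydroxy-6-methyl-3-(side chain)cyclohex-5-en-1-one
Product: 11 6-methyl-3-(side chain)-2,4-bis(triethylsilyloxy)cyclohex-5-en-1-one
Conditions: TESOTf (2.5 equiv), 2,6-lutidine, CH2Cl2, −78 °C
Reagents that add atoms: triethylsilyl trifluoromethanesulfonate, CC[Si](CC)(CC)OS(=O)(=O)C(F)(F)F
Why: Silyl triflate silylation of both secondary hydroxyls should mask the α-ketol and turn the C4 allylic hydroxyl into a bulky ether that cannot direct the later epoxidation.

Step 8
Reactants: 11 6-methyl-3-(side chain)-2,4-bis(triethylsilyloxy)cyclohex-5-en-1-one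
Product: 12 6-methyl-3-(side chain)-2,4-bis(triethylsilyloxy)cyclohex-5-en-1-ol (1-OH cis to the C3 side chain and trans to 2-OTES)
Conditions: NaBH4, CeCl3·7H2O, MeOH, −78 °C
Reagents that add atoms: none
Why: Luche 1,2-reduction with axial hydride delivery on the all-equatorial half-chair should give the equatorial C1 alcohol, on the face of the C3 side chain, as in the reduction of carvone to cis-carveol.

Step 9
Reactants: 12 6-methyl-3-(side chain)-2,4-bis(triethylsilyloxy)cyclohex-5-en-1-ol
Product: 13 5,6-epoxy-6-methyl-3-(side chain)-2,4-bis(triethylsilyloxy)cyclohexan-1-ol (epoxide cis to 1-OH, on the face of the C3 side chain)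
Conditions: VO(acac)2 (5 mol%), t-BuOOH, CH2Cl2, 0 °C
Reagents that add atoms: tert-butyl hydroperoxide, CC(C)(C)OO
Why: Vanadium-catalysed hydroxyl-directed epoxidation should deliver oxygen syn to the C1 hydroxyl and anti to the C4 silyl ether, and only to the allylic-alcohol alkene, leaving the side-chain alkenes untouched.

Step 10
Reactants: 13 5,6-epoxy-6-methyl-3-(side chain)-2,4-bis(triethylsilyloxy)cyclohexan-1-ol
Product: 14 5,6-epoxy-6-methyl-3-(side chain)-2,4-bis(triethylsilyloxy)cyclohexan-1-one (epoxide trans to the 4-OTES group)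
Conditions: Dess–Martin periodinane, NaHCO3, CH2Cl2, rt
Reagents that add atoms: none
Why: Dess–Martin oxidation should return the C1 ketone under buffered conditions that leave the epoxide, the silyl ethers and the angelate intact.

Step 11
Reactants: 14 5,6-epoxy-6-methyl-3-(side chain)-2,4-bis(triethylsilyloxy)cyclohexan-1-one
Product: 15 (2R,3S,4S,5S,6R)-2,4,5,6-tetrahydroxy-6-methyl-3-(side chain)cyclohexan-1-one
Conditions: HClO4 (0.2 M aq.), THF, rt to 40 °C
Reagents that add atoms: water, O
Why: Aqueous acid should remove both triethylsilyl ethers and open the α,β-epoxy ketone by attack of water at C5 (the β-carbon, trans-diaxial opening by the Fürst–Plattner rule) with inversion, which sets 5-OH cis to 4-OH and trans to the 6-OH kept from the epoxide.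

Step 12
Reactants: 15 (2R,3S,4S,5S,6R)-2,4,5,6-tetrahydroxy-6-methyl-3-(side chain)cyclohexan-1-one
Product: 16 (2R,3S,4S,5S,6R)-2,4-bis(angeloyloxy)-5,6-dihydroxy-6-methyl-3-(side chain)cyclohexan-1-one
Conditions: angelic acid (2.3 equiv), 2,4,6-trichlorobenzoyl chloride, Et3N, toluene, rt; then 15, THF/toluene, 60 °C
Reagents that add atoms: angelic acid, C/C=C(/C)C(=O)O
Why: Yamaguchi esterification under steric control should acylate the two equatorial hydroxyls at C2 and C4 and leave the axial C5 hydroxyl next to the quaternary C6 (the analogue of the unreactive axial 4-OH of galactopyranosides) and the tertiary C6 hydroxyl free.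

Step 13
Reactants: 16 (2R,3S,4S,5S,6R)-2,4-bis(angeloyloxy)-5,6-dihydroxy-6-methyl-3-(side chain)cyclohexan-1-one
Product: 17 (2R,3S,4S,5S,6R)-2,4-bis(angeloyloxy)-5,6-dihydroxy-6-methyl-3-{(3S)-3-(angeloyloxy)-4-[(2R)-3,3-dimethyloxiran-2-yl]but-1-en-2-yl}cyclohexan-1-one
Conditions: D-fructose-derived Shi ketone (0.5 equiv), KHSO5 (as Oxone, 2KHSO5·KHSO4·K2SO4), K2CO3, Bu4NHSO4, MeCN/dimethoxymethane/aq. Na2B4O7 buffer, 0 °C, short reaction time
Reagents that add atoms: potassium peroxymonosulfate, [K+].[O-]S(=O)(=O)OO
Why: Shi asymmetric epoxidation, in which the electrophilic chiral dioxirane selects the only electron-rich trisubstituted alkene and its spiro transition state sets the epoxide carbon as R under reagent control.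

Compound list
1 | (2E)-4,4-dimethoxy-2-methylbut-2-enal | COC(OC)/C=C(\C)C=O | starting material
2 | (2E,4S)-1,1-dimethoxy-3-methylhepta-2,6-dien-4-ol | COC(OC)/C=C(\C)[C@H](CC=C)O | intermediate
3 | (2E,4S)-1,1-dimethoxy-3,7-dimethylocta-2,6-dien-4-ol | COC(OC)/C=C(\C)[C@H](CC=C(C)C)O | intermediate
4 | (2E,4S)-1,1-dimethoxy-3,7-dimethylocta-2,6-dien-4-yl angelate | COC(OC)/C=C(\C)[C@H](CC=C(C)C)OC(=O)/C(C)=C\C | intermediate
5 | (2E,4S)-3,7-dimethyl-1-oxoocta-2,6-dien-4-yl angelate | O=C/C=C(\C)[C@H](CC=C(C)C)OC(=O)/C(C)=C\C | intermediate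
6 | 3-methylfuran-2(5H)-one | CC1=CCOC1=O | starting material
7 | {[(1E,4S)-4-(angeloyloxy)-7-methyl-3-methylideneocta-1,6-dien-1-yl]oxy}diisopropylsilyl trifluoromethanesulfonate (not isolated) | C=C(/C=C/O[Si](C(C)C)(C(C)C)OS(=O)(=O)C(F)(F)F)[C@H](CC=C(C)C)OC(=O)/C(C)=C\C | intermediate
8 | (1E,4S)-1-{[diisopropyl(3-methylfuran-2-yloxy)silyl]oxy}-7-methyl-3-methylideneocta-1,6-dien-4-yl angelate | C=C(/C=C/O[Si](C(C)C)(C(C)C)Oc1occc1C)[C@H](CC=C(C)C)OC(=O)/C(C)=C\C | intermediate
9 | cycloadduct: 7-oxabicyclo[2.2.1]hept-5-ene in which the former furan oxygen bridges C1 and C4; the C1 oxygen and the exo C2 oxygen are tied in a 2,2-diisopropyl-1,3-dioxa-2-silolane; side chain endo on C3; methyl on C6 (not isolated) | C=C([C@H]1[C@H]2C=C(C)[C@@]3(O2)O[Si](C(C)C)(C(C)C)O[C@H]13)[C@H](CC=C(C)C)OC(=O)/C(C)=C\C | intermediate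
10 | 2,4-dihydroxy-6-methyl-3-(side chain)cyclohex-5-en-1-one; 2-OH and 4-OH cis, side chain trans to both | C=C([C@H]1[C@H](O)C=C(C)C(=O)[C@@H]1O)[C@H](CC=C(C)C)OC(=O)/C(C)=C\C | intermediate
11 | 2,4-bis(triethylsilyl) ether of 10 | C=C([C@H]1[C@H](O[Si](CC)(CC)CC)C=C(C)C(=O)[C@@H]1O[Si](CC)(CC)CC)[C@H](CC=C(C)C)OC(=O)/C(C)=C\C | intermediate
12 | C1 allylic alcohol from 11; 1-OH cis to the C3 side chain, trans to 2-OTES | C=C([C@H]1[C@H](O[Si](CC)(CC)CC)C=C(C)[C@@H](O)[C@@H]1O[Si](CC)(CC)CC)[C@H](CC=C(C)C)OC(=O)/C(C)=C\C | intermediate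
13 | 5,6-epoxy alcohol; epoxide cis to 1-OH and to the C3 side chain, trans to 4-OTES | C=C([C@H]1[C@H](O[Si](CC)(CC)CC)[C@H]2O[C@@]2(C)[C@@H](O)[C@@H]1O[Si](CC)(CC)CC)[C@H](CC=C(C)C)OC(=O)/C(C)=C\C | intermediate
14 | 5,6-epoxy ketone; epoxide on the face of the C3 side chain, trans to 4-OTES | C=C([C@H]1[C@H](O[Si](CC)(CC)CC)[C@H]2O[C@@]2(C)C(=O)[C@@H]1O[Si](CC)(CC)CC)[C@H](CC=C(C)C)OC(=O)/C(C)=C\C | intermediate
15 | (2R,3S,4S,5S,6R)-2,4,5,6-tetrahydroxy-6-methyl-3-(side chain)cyclohexan-1-one | C=C([C@H]1[C@H](O)[C@H](O)[C@@](C)(O)C(=O)[C@@H]1O)[C@H](CC=C(C)C)OC(=O)/C(C)=C\C | intermediate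
16 | (2R,3S,4S,5S,6R)-2,4-bis(angeloyloxy)-5,6-dihydroxy-6-methyl-3-(side chain)cyclohexan-1-one | C=C([C@H]1[C@H](OC(=O)/C(C)=C\C)[C@H](O)[C@@](C)(O)C(=O)[C@@H]1OC(=O)/C(C)=C\C)[C@H](CC=C(C)C)OC(=O)/C(C)=C\C | intermediate
17 | (2R,3S,4S,5S,6R)-2,4-bis(angeloyloxy)-5,6-dihydroxy-6-methyl-3-{(3S)-3-(angeloyloxy)-4-[(2R)-3,3-dimethyloxiran-2-yl]but-1-en-2-yl}cyclohexan-1-one | C=C([C@H]1[C@H](OC(=O)/C(C)=C\C)[C@H](O)[C@@](C)(O)C(=O)[C@@H]1OC(=O)/C(C)=C\C)[C@H](C[C@H]1OC1(C)C)OC(=O)/C(C)=C\C | target

Total step count: 13
Longest linear sequence: 13 steps (1 to 17; 6 enters at step 5)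

Steps most likely to fail

1. Step 6 (key step). The bis-enol silane may be lost to desilylation or vinylogous Mukaiyama-type oligomerisation before it cyclises, the cycloaddition/cycloreversion balance may be unfavourable, or the facial selectivity relative to the side-chain stereocentre may be poor.

2. Step 5. Symmetric bis-silylation, competing γ-deprotonation at the acyloxy-bearing carbon, or hydrolysis of the mixed silane on isolation may occur. The fallback sets out from 5 and 6 and returns at 8; it replaces the one-pot soft enolisation by two separate hard-enolate silylations. 6 with excess iPr2SiCl2 and Et3N should give, after distillation, chloro(diisopropyl)(3-methylfuran-2-yloxy)silane F1. The potassium dienolate F2, made from 5 with KN(SiMe3)2 in THF at −78 °C by kinetic removal of a proton from the methyl cis to the formyl group, is then O-silylated by F1 to give 8.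

3. Step 12. Over-acylation at the C5 hydroxyl, acyl migration between the C4 and C5 oxygens, or Z to E isomerisation of the angelates under forcing conditions may occur. The fallback sets out from 15 and returns at 16; it replaces steric control by template control. Under catalysis by 2-aminoethyl diphenylborinate (10 mol%, i-Pr2NEt, MeCN, 0 °C), the cis C4/C5 diol is bound as a borinate and freshly prepared angeloyl chloride should acylate only its equatorial C4 oxygen to give the 4-mono-angelate F3. One equivalent of the angelic 2,4,6-trichlorobenzoic mixed anhydride then esterifies the remaining equatorial C2 hydroxyl to give 16.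

Further compounds
F1 | step 5 | chloro(diisopropyl)(3-methylfuran-2-yloxy)silane | Cc1ccoc1O[Si](Cl)(C(C)C)C(C)C
F2 | step 5 | potassium (1E)-dienolate of 5 | [K+].[O-]/C=C/C(=C)[C@H](CC=C(C)C)OC(=O)/C(C)=C\C
F3 | step 12 | (2R,3R,4S,5S,6R)-4-(angeloyloxy)-2,5,6-trihydroxy-6-methyl-3-(side chain)cyclohexan-1-one | C=C([C@H]1[C@H](OC(=O)/C(C)=C\C)[C@H](O)[C@@](C)(O)C(=O)[C@@H]1O)[C@H](CC=C(C)C)OC(=O)/C(C)=C\C
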